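I decided to follow one race, the one between target being made and target turning into isomer of the product.

| flask | starting material | protic impurity | temperature | time | remark |
|---|---|---|---|---|---|
| Wednesday's | 0.75 M | 0.750 M | 35 °C | 8.0 min |  |
| Saturday's | 0.75 M | 0.750 M |  | 8.0 min | at 20 °C until 1.5 min, from then on at 35 °C |
| Tuesday's | 0.75 M | 0.750 M | 20 °C | 8.0 min |  |

    other conformer → isomer of the product (k1 = 0.00128 s⁻¹, Ea1 = 80.0 kJ mol⁻¹)
    2 starting material → self-condensation product (k2 = 8.20 × 10⁻⁷ M⁻¹ s⁻¹, Ea2 = 100 kJ mol⁻¹)
    starting material → target (k3 = 0.00163 s⁻¹, Ea3 = 84.0 kJ mol⁻¹)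
    starting material ⇌ other conformer (K4 = 16, k4 = 0.00117 s⁻¹, Ea4 = 81.0 kJ mol⁻¹, ΔH4 = 2.00 kJ mol⁻¹)
    starting material + protic impurity → quenched substrate (k5 = 9.02 × 10⁻⁴ M⁻¹ s⁻¹, Ea5 = 66.0 kJ mol⁻¹)
    target ⇌ isomer of the product (K6 = 0.32, k6 = 0.00155 s⁻¹, Ea6 = 79.0 kJ mol⁻¹, ΔH6 = −13.0 kJ mol⁻¹)
    other conformer ⇌ dormant form (K7 = 0.78, k7 = 0.00345 s⁻¹, Ea7 = 89.0 kJ mol⁻¹, ΔH7 = −73.0 kJ mol⁻¹)
    (constants at 35 °C)

- a species is counted by the starting material in it: one self-condensation product counts as two
- for a step with 2 of a species take k times the square, and two of it per event
- all constants are for 35 °C and move with temperature by the activation energies and enthalpies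
- in a conversion other conformer counts as not yet reacted

- the flask with the highest share of target in all that became target or isomer of the product ("all alike" if they lie within 1.5 percentage points) (Wednesday's / Saturday's / Tuesday's / all alike)
- share of target in all that became target or isomer of the product, Wednesday's
- share of target in all that became target or isomer of the product, Saturday's
- share of target in all that became target or isomer of the product, Tuesday's

Target and isomer of the product relax towards each other at the forward plus the back rate constant, 0.00639 s⁻¹ at 35 °C. I multiplied this by the time and got N, the number of relaxation times a flask holds: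

N = 3.07 for Wednesday's

For Tuesday's, at 20 °C, the constants moved, and the equilibrium share of target moved with them:

3.20 × 10⁻⁴ s⁻¹, K = 0.415, N = 0.524

Large N means thermodynamic control, with the share at its equilibrium value x, and small N means kinetic control. Target made at a steady pace has ages spread evenly, so the correction to x carries a memory M:

M = (1 − e^−N)/N, share = x + (1 − x)·M

Wednesday's: x = 75.8%, M = 0.311, share 83.3%

Tuesday's: x = 70.7%, M = 0.778, share 93.5%

Saturday's holds 2.59, less than Wednesday's, so I placed it a little above Wednesday's.

Was one number enough? Not for the figures. Of what starting material sends to target or other conformer, 41.8% takes the conformer, which reaches the isomer without passing target. My shares therefore count too little isomer of the product. With that stream put into the isomer at once, my reckoning for Wednesday's falls to 70.3%. The step from other conformer to isomer has a constant-times-time of 0.614 in Wednesday's but 0.124 in Tuesday's, so I expected Tuesday's to stay nearer its first figure and, with the smallest N, to stand highest.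

The forecast gave 76.3%, 77.4% and 89.7%, named Tuesday's, and said of the cold flask “Isomer therefore lags”. Its figures for Wednesday's and Tuesday's lay below my first shares.

The flasks gave 76.2% for Wednesday's, 77.4% for Saturday's and 89.7% for Tuesday's, so Tuesday's stood highest, as the forecast and I had said, and the forecast's figures held. Wednesday's self-condensation product reached 0.0173% at the end and made no difference to the share. Wednesday's N of 3.07 stayed larger than Tuesday's 0.524. Left ten times as long, Tuesday's flask holds N = 5.24, and its share stood at 69.8%, beside its cold x of 70.7%.

For a flask like Wednesday's kept at 60 °C, I reckoned K = 0.219 and N = 41.9, so M = 0.0238 and the share should sit close to x = 82.1%. That flask gave 82.0%.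

The numbers are invented; no experiment stands behind them.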